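**Assumption:** the facial sense of the ligand-controlled steps (ProPhenol in step 4, Kishi sulfonamide in step 10, tartrate in step 14) is taken from the published models; if a step gives the antipodal carbinol, the mirror-image ligand is used. Positions are quoted with germacrane numbering (C1–C15) of the target.

## Retrosynthetic overview

1. Target ⇐ desilylation, peracid epoxidation of C1=C10, and Yamaguchi acylation of C8–OH with preformed (2S,3S)-epoxyangelic acid ⇐ macrocyclic hydroxy lactone 22.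
2. Key disconnection C7–C8: the ten-membered ring is closed by SmI2 ketyl radical addition of the C8 aldehyde to a 3-(acetoxymethyl)butenolide, with loss of acetate; this sets C7 and C8 and unveils the exocyclic methylene.
3. Butenolide (C6) ⇐ Z-enal + (Z)-β-iodoacrylate by asymmetric Ni/Cr coupling and lactonisation; Z-C4=C5 ⇐ syn methylcupration of an ynoate; C3 ⇐ Zn–ProPhenol propiolate addition.
4. C8–C3 chain with E-C1=C10 ⇐ but-3-yn-1-ol by Zr-catalysed carboalumination and ethylene oxide opening.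
5. Ring order: butenolide → ten-membered carbocycle → side-chain oxirane (arrives with the acid) → ring oxirane last.

## Route

Step 1
Reactants: 1 but-3-yn-1-ol
Product: 2 triethyl(but-3-yn-1-yloxy)silane
Conditions: TESCl, imidazole, CH2Cl2, 0 °C → rt
Reagents that add atoms: chlorotriethylsilane, CC[Si](Cl)(CC)CC
Why: Standard silyl ether formation masks the primary alcohol as a TES ether that later serves as a latent aldehyde.

Step 2
Reactants: 2 triethyl(but-3-yn-1-yloxy)silane, 3 oxirane
Product: 6 (3E)-4-methyl-6-(triethylsilyloxy)hex-3-en-1-ol, via alkenyldimethylalane 4 (not isolated), via lithium alkenylalanate 5 (not isolated)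
Conditions: AlMe3, Cp2ZrCl2 (0.25 equiv), CH2Cl2, 0 °C → rt; evaporate; n-BuLi, hexane/THF, −78 → 0 °C; oxirane, −78 °C → rt
Reagents that add atoms: trimethylaluminium, C[Al](C)C
Why: Negishi Zr-catalysed syn-carboalumination sets the E-trisubstituted C1=C10 alkene with its C14 methyl regio- and stereospecifically, and the derived alanate opens oxirane by SN2 with retention of alkene geometry to add C2–C3.

Step 3
Reactants: 6 (3E)-4-methyl-6-(triethylsilyloxy)hex-3-en-1-ol
Product: 7 (3E)-4-methyl-6-(triethylsilyloxy)hex-3-enal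
Conditions: Dess–Martin periodinane, NaHCO3 (buffer), CH2Cl2, 0 °C; used crude
Reagents that add atoms: none
Why: Dess–Martin oxidation is mild and non-basic, so the β,γ-unsaturated aldehyde forms without migration of the alkene into conjugation.

Step 4
Reactants: 7 (3E)-4-methyl-6-(triethylsilyloxy)hex-3-enal, 8 methyl propiolate
Product: 9 methyl (4S,6E)-4-hydroxy-7-methyl-9-(triethylsilyloxy)non-6-en-2-ynoate
Conditions: (R,R)-ProPhenol (20 mol %), Me2Zn, Ph3P=O (40 mol %), toluene, 4 °C
Reagents that add atoms: none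
Why: Trost's dinuclear Zn–ProPhenol alkynylation adds the zinc acetylide of methyl propiolate to one enantioface of the aldehyde, setting C3 as S under catalyst control and bringing in C4–C6.

Step 5
Reactants: 9 methyl (4S,6E)-4-hydroxy-7-methyl-9-(triethylsilyloxy)non-6-en-2-ynoate
Product: 10 methyl (4S,6E)-7-methyl-4,9-bis(triethylsilyloxy)non-6-en-2-ynoate
Conditions: TESCl, imidazole, DMAP (cat.), CH2Cl2, 0 °C
Reagents that add atoms: chlorotriethylsilane, CC[Si](Cl)(CC)CC
Why: Silyl ether formation protects C3–OH so that the Z-enoate made next cannot lactonise and C8–OH can later be acylated selectively.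

Step 6
Reactants: 10 methyl (4S,6E)-7-methyl-4,9-bis(triethylsilyloxy)non-6-en-2-ynoate
Product: 11 methyl (2Z,4S,6E)-3,7-dimethyl-4,9-bis(triethylsilyloxy)nona-2,6-dienoate
Conditions: Me2CuLi (MeLi, CuI), THF, −78 °C; MeOH quench at −78 °C
Reagents that add atoms: lithium dimethylcuprate, [Li+].C[Cu-]C
Why: Gilman conjugate addition to the ynoate is a syn carbocupration, and protonation at −78 °C with retention gives the 2Z-enoate in which C3 and C6 are cis, fixing the Z-C4=C5 alkene with its C15 methyl.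

Step 7
Reactants: 11 methyl (2Z,4S,6E)-3,7-dimethyl-4,9-bis(triethylsilyloxy)nona-2,6-dienoate
Product: 12 (2Z,4S,6E)-3,7-dimethyl-4,9-bis(triethylsilyloxy)nona-2,6-dien-1-ol
Conditions: DIBAL-H (2.5 equiv), CH2Cl2, −78 °C; Rochelle salt
Reagents that add atoms: none
Why: DIBAL-H 1,2-reduction of the enoate gives the allylic alcohol without touching the silyl ethers or the alkene geometry.

Step 8
Reactants: 12 (2Z,4S,6E)-3,7-dimethyl-4,9-bis(triethylsilyloxy)nona-2,6-dien-1-ol
Product: 13 (2Z,4S,6E)-3,7-dimethyl-4,9-bis(triethylsilyloxy)nona-2,6-dienal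
Conditions: MnO2, CH2Cl2, rt
Reagents that add atoms: none
Why: MnO2 oxidises allylic alcohols chemoselectively under neutral conditions, so the Z-enal (neral type) is obtained without Z/E isomerisation.

Step 9
Reactants: 8 methyl propiolate, 14 formaldehyde (from cracked paraformaldehyde)
Product: 16 methyl (2Z)-2-(acetoxymethyl)-3-iodoprop-2-enoate, via hydroxymethyl iodoacrylate 15 (not isolated)
Conditions: Et2AlI, CH2Cl2, −78 °C; CH2O (gas), −78 → −40 °C; then Ac2O, pyridine, DMAP, → 0 °C
Reagents that add atoms: diethylaluminium iodide, CC[Al](I)CC; acetic anhydride, CC(=O)OC(C)=O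
Why: Kishi-type iodide-triggered halo-aldol (β-iodo Morita–Baylis–Hillman reaction): conjugate addition of iodide gives a β-iodoallenolate that adds to formaldehyde to give the kinetic Z-iodoacrylate, and the aluminium alkoxide is acetylated in the same flask.

Step 10
Reactants: 13 (2Z,4S,6E)-3,7-dimethyl-4,9-bis(triethylsilyloxy)nona-2,6-dienal, 16 methyl (2Z)-2-(acetoxymethyl)-3-iodoprop-2-enoate
Product: 18 [(5R)-5-[(1Z,3S,5E)-2,6-dimethyl-3,8-bis(triethylsilyloxy)octa-1,5-dien-1-yl]-2-oxo-2,5-dihydrofuran-3-yl]methyl acetate, via hydroxy trienoate 17 (not isolated)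
Conditions: CrCl2 (4 equiv), Kishi (S)-oxazoline–sulfonamide ligand, Et3N, NiCl2(2,9-dimethylphenanthroline) (cat.), THF/MeCN, rt; lactonisation on work-up
Reagents that add atoms: none
Why: Asymmetric Nozaki–Hiyama–Kishi alkenylation: the (Z)-β-carbomethoxyvinyl chromium species forms with retention, ligand-controlled 1,2-addition to the enal sets C6 as R, and the Z-γ-alkoxide lactonises onto the cis ester to give the butenolide.

Step 11
Reactants: 18 [(5R)-5-[(1Z,3S,5E)-2,6-dimethyl-3,8-bis(triethylsilyloxy)octa-1,5-dien-1-yl]-2-oxo-2,5-dihydrofuran-3-yl]methyl acetate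
Product: 19 [(5R)-5-[(1Z,3S,5E)-2,6-dimethyl-8-oxo-3-(triethylsilyloxy)octa-1,5-dien-1-yl]-2-oxo-2,5-dihydrofuran-3-yl]methyl acetate
Conditions: (COCl)2, DMSO, CH2Cl2, −78 → −30 °C; i-Pr2NEt, −78 → −20 °C; used crude
Reagents that add atoms: none
Why: Under Swern conditions a primary TES ether is cleaved and oxidised directly to the aldehyde while the hindered secondary TES ether survives (selective oxidative desilylation), and Hünig's base at low temperature avoids conjugation of the β,γ-unsaturated aldehyde.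

Step 12
Reactants: 19 [(5R)-5-[(1Z,3S,5E)-2,6-dimethyl-8-oxo-3-(triethylsilyloxy)octa-1,5-dien-1-yl]-2-oxo-2,5-dihydrofuran-3-yl]methyl acetate
Product: 22 (3aR,4R,6E,9S,10Z,11aR)-4-hydroxy-6,10-dimethyl-3-methylidene-9-(triethylsilyloxy)-3a,4,5,8,9,11a-hexahydrocyclodeca[b]furan-2(3H)-one, via samarium ketyl 20 (not isolated), via samarium enolate 21 (not isolated)
Conditions: SmI2 (2.5 equiv), THF, 0.002 M (syringe-pump addition of 19), −78 → −20 °C; pH 7 buffer at −78 °C
Reagents that add atoms: none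
Why: Proposed new method: SmI2 reduces the aldehyde to a ketyl radical that adds 10-exo to the β-carbon (C7) of the tethered butenolide anti to the C6–C5 bond (trans lactone) through a Sm(III) chelate between ketyl oxygen and lactone carbonyl that places O8 syn to C11 (8R), a second SmI2 reduces the α-radical to the samarium enolate, and E1cB loss of acetate unveils the exocyclic methylene (a radical SN2′ overall); the closest known chemistry is the SmI2 ketyl–olefin (Fukuzawa) coupling of aldehydes with acrylates and butenolides, SmI2 Barbier and Reformatsky macrocyclisations, and β-elimination from enolates of Baylis–Hillman acetates.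

Step 13
Reactants: 23 angelic acid [(2Z)-2-methylbut-2-enoic acid]
Product: 24 (2Z)-2-methylbut-2-en-1-ol
Conditions: LiAlH4, Et2O, 0 °C
Reagents that add atoms: none
Why: Hydride reduction of the carboxylic acid gives the allylic alcohol with the angelate Z geometry intact.

Step 14
Reactants: 24 (2Z)-2-methylbut-2-en-1-ol
Product: 25 [(2R,3S)-2,3-dimethyloxiran-2-yl]methanol
Conditions: Ti(Oi-Pr)4 (cat.), D-(−)-DIPT, t-BuOOH, 4 Å MS, CH2Cl2, −20 °C
Reagents that add atoms: tert-butyl hydroperoxide, CC(C)(C)OO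
Why: Sharpless asymmetric epoxidation with D-(−)-tartrate delivers oxygen to the face that gives the (2R,3S)-epoxy alcohol, and syn addition keeps CH2OH and the C3 methyl cis.

Step 15
Reactants: 25 [(2R,3S)-2,3-dimethyloxiran-2-yl]methanol
Product: 26 (2S,3S)-2,3-dimethyloxirane-2-carboxylic acid
Conditions: RuCl3·xH2O (cat.), NaIO4, CCl4/MeCN/H2O, rt
Reagents that add atoms: sodium periodate, [Na+].[O-]I(=O)(=O)=O; water, O
Why: Sharpless RuO4 oxidation takes the primary epoxy alcohol to the acid without touching the oxirane; the same stereocentres become 2S,3S only through the CIP priority change.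

Step 16
Reactants: 22 (3aR,4R,6E,9S,10Z,11aR)-4-hydroxy-6,10-dimethyl-3-methylidene-9-(triethylsilyloxy)-3a,4,5,8,9,11a-hexahydrocyclodeca[b]furan-2(3H)-one, 26 (2S,3S)-2,3-dimethyloxirane-2-carboxylic acid
Product: 28 (3aR,4R,6E,9S,10Z,11aR)-6,10-dimethyl-3-methylidene-2-oxo-9-(triethylsilyloxy)-2,3,3a,4,5,8,9,11a-octahydrocyclodeca[b]furan-4-yl (2S,3S)-2,3-dimethyloxirane-2-carboxylate, via Yamaguchi mixed anhydride 27 (not isolated)
Conditions: 26, 2,4,6-Cl3C6H2COCl, Et3N, THF, rt; then 22, DMAP, toluene, rt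
Reagents that add atoms: none
Why: Yamaguchi esterification acylates the hindered secondary C8–OH through the mixed anhydride and acyl-DMAP species with retention at C8 and no epimerisation of the α-quaternary epoxy acid.

Step 17
Reactants: 28 (3aR,4R,6E,9S,10Z,11aR)-6,10-dimethyl-3-methylidene-2-oxo-9-(triethylsilyloxy)-2,3,3a,4,5,8,9,11a-octahydrocyclodeca[b]furan-4-yl (2S,3S)-2,3-dimethyloxirane-2-carboxylate
Product: 29 3-O-triethylsilyl ether of the target [(1R,10R)-1,10-epoxide of 28]
Conditions: m-CPBA (1.05 equiv), NaHCO3 (buffer), CH2Cl2, 0 °C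
Reagents that add atoms: meta-chloroperoxybenzoic acid, OOC(=O)c1cccc(Cl)c1
Why: Prilezhaev epoxidation is chemoselective for the electron-richest, strained E-C1=C10 alkene (C4=C5 is deactivated by two allylic oxygens and the enoate alkene is electron-poor), and attack on its exposed outer face in the ground-state conformer is expected to give the 1R,10R epoxide, by analogy with peracid epoxidation of germacranolide 1(10)-alkenes.

Step 18
Reactants: 29 3-O-triethylsilyl ether of the target
Product: 30 target, (1R,3S,4Z,6R,7R,8R,10R)-1,10-epoxy-3-hydroxygermacra-4,11(13)-dien-12,6-olid-8-yl (2S,3S)-2,3-dimethyloxirane-2-carboxylate (CNP0268255.2)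
Conditions: HF·pyridine, excess pyridine, THF, 0 °C
Reagents that add atoms: none
Why: Buffered fluoride desilylation removes the secondary TES ether under near-neutral conditions that leave both oxiranes, the ester and the α-methylene lactone intact.

## Compound list

1 | but-3-yn-1-ol | C#CCCO | starting material
2 | triethyl(but-3-yn-1-yloxy)silane | C#CCCO[Si](CC)(CC)CC | intermediate
3 | oxirane | C1CO1 | starting material
4 | alkenyldimethylalane: dimethyl[(1E)-2-methyl-4-(triethylsilyloxy)but-1-en-1-yl]alane | C[Al](C)/C=C(\C)CCO[Si](CC)(CC)CC | intermediate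
5 | lithium alkenylalanate: lithium butyl(dimethyl)[(1E)-2-methyl-4-(triethylsilyloxy)but-1-en-1-yl]alanate | [Li+].CCCC[Al-](C)(C)/C=C(\C)CCO[Si](CC)(CC)CC | intermediate
6 | (3E)-4-methyl-6-(triethylsilyloxy)hex-3-en-1-ol | OCC/C=C(\C)CCO[Si](CC)(CC)CC | intermediate
7 | (3E)-4-methyl-6-(triethylsilyloxy)hex-3-enal | O=CC/C=C(\C)CCO[Si](CC)(CC)CC | intermediate
8 | methyl propiolate | C#CC(=O)OC | starting material
9 | methyl (4S,6E)-4-hydroxy-7-methyl-9-(triethylsilyloxy)non-6-en-2-ynoate | COC(=O)C#C[C@@H](O)C/C=C(\C)CCO[Si](CC)(CC)CC | intermediate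
10 | methyl (4S,6E)-7-methyl-4,9-bis(triethylsilyloxy)non-6-en-2-ynoate | COC(=O)C#C[C@@H](O[Si](CC)(CC)CC)C/C=C(\C)CCO[Si](CC)(CC)CC | intermediate
11 | methyl (2Z,4S,6E)-3,7-dimethyl-4,9-bis(triethylsilyloxy)nona-2,6-dienoate | COC(=O)/C=C(/C)[C@@H](O[Si](CC)(CC)CC)C/C=C(\C)CCO[Si](CC)(CC)CC | intermediate
12 | (2Z,4S,6E)-3,7-dimethyl-4,9-bis(triethylsilyloxy)nona-2,6-dien-1-ol | OC/C=C(/C)[C@@H](O[Si](CC)(CC)CC)C/C=C(\C)CCO[Si](CC)(CC)CC | intermediate
13 | (2Z,4S,6E)-3,7-dimethyl-4,9-bis(triethylsilyloxy)nona-2,6-dienal | O=C/C=C(/C)[C@@H](O[Si](CC)(CC)CC)C/C=C(\C)CCO[Si](CC)(CC)CC | intermediate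
14 | formaldehyde (supplied as paraformaldehyde) | C=O | starting material
15 | hydroxymethyl iodoacrylate: methyl (2Z)-2-(hydroxymethyl)-3-iodoprop-2-enoate (present as its aluminium alkoxide) | COC(=O)/C(CO)=C\I | intermediate
16 | methyl (2Z)-2-(acetoxymethyl)-3-iodoprop-2-enoate | COC(=O)/C(COC(C)=O)=C\I | intermediate
17 | hydroxy trienoate: methyl (2Z,4R,5Z,7S,9E)-2-(acetoxymethyl)-4-hydroxy-6,10-dimethyl-7,12-bis(triethylsilyloxy)dodeca-2,5,9-trienoate (present as its chromium alkoxide) | COC(=O)/C(COC(C)=O)=C\[C@H](O)/C=C(/C)[C@@H](O[Si](CC)(CC)CC)C/C=C(\C)CCO[Si](CC)(CC)CC | intermediate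
18 | [(5R)-5-[(1Z,3S,5E)-2,6-dimethyl-3,8-bis(triethylsilyloxy)octa-1,5-dien-1-yl]-2-oxo-2,5-dihydrofuran-3-yl]methyl acetate | CC(=O)OCC1=C[C@@H](/C=C(/C)[C@@H](O[Si](CC)(CC)CC)C/C=C(\C)CCO[Si](CC)(CC)CC)OC1=O | intermediate
19 | [(5R)-5-[(1Z,3S,5E)-2,6-dimethyl-8-oxo-3-(triethylsilyloxy)octa-1,5-dien-1-yl]-2-oxo-2,5-dihydrofuran-3-yl]methyl acetate | CC(=O)OCC1=C[C@@H](/C=C(/C)[C@@H](O[Si](CC)(CC)CC)C/C=C(\C)CC=O)OC1=O | intermediate
20 | samarium ketyl: C8 ketyl radical anion of 19 (Sm(III) counter-ion omitted) | CC(=O)OCC1=C[C@@H](/C=C(/C)[C@@H](O[Si](CC)(CC)CC)C/C=C(\C)C[CH][O-])OC1=O | intermediate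
21 | samarium enolate: ring-closed lactone enolate C8-alkoxide still carrying the acetoxymethyl group (Sm(III) counter-ions omitted) | CC(=O)OCC1=C([O-])O[C@@H]2/C=C(/C)[C@@H](O[Si](CC)(CC)CC)C/C=C(\C)C[C@@H]([O-])[C@@H]12 | intermediate
22 | (3aR,4R,6E,9S,10Z,11aR)-4-hydroxy-6,10-dimethyl-3-methylidene-9-(triethylsilyloxy)-3a,4,5,8,9,11a-hexahydrocyclodeca[b]furan-2(3H)-one | C=C1C(=O)O[C@@H]2/C=C(/C)[C@@H](O[Si](CC)(CC)CC)C/C=C(\C)C[C@@H](O)[C@@H]12 | intermediate
23 | angelic acid, (2Z)-2-methylbut-2-enoic acid | C/C=C(/C)C(=O)O | starting material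
24 | (2Z)-2-methylbut-2-en-1-ol | C/C=C(/C)CO | intermediate
25 | [(2R,3S)-2,3-dimethyloxiran-2-yl]methanol | OC[C@@]1(C)O[C@H]1C | intermediate
26 | (2S,3S)-2,3-dimethyloxirane-2-carboxylic acid | OC(=O)[C@@]1(C)O[C@H]1C | intermediate
27 | Yamaguchi mixed anhydride: (2S,3S)-2,3-dimethyloxirane-2-carboxylic 2,4,6-trichlorobenzoic anhydride | O=C(OC(=O)[C@@]1(C)O[C@H]1C)c1c(Cl)cc(Cl)cc1Cl | intermediate
28 | (3aR,4R,6E,9S,10Z,11aR)-6,10-dimethyl-3-methylidene-2-oxo-9-(triethylsilyloxy)-2,3,3a,4,5,8,9,11a-octahydrocyclodeca[b]furan-4-yl (2S,3S)-2,3-dimethyloxirane-2-carboxylate | C=C1C(=O)O[C@@H]2/C=C(/C)[C@@H](O[Si](CC)(CC)CC)C/C=C(\C)C[C@@H](OC(=O)[C@@]3(C)O[C@H]3C)[C@@H]12 | intermediate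
29 | 3-O-triethylsilyl ether of the target [(1R,10R)-1,10-epoxide of 28] | C=C1C(=O)O[C@@H]2/C=C(/C)[C@@H](O[Si](CC)(CC)CC)C[C@H]3O[C@]3(C)C[C@@H](OC(=O)[C@@]3(C)O[C@H]3C)[C@@H]12 | intermediate
30 | (1R,3S,4Z,6R,7R,8R,10R)-1,10-epoxy-3-hydroxygermacra-4,11(13)-dien-12,6-olid-8-yl (2S,3S)-2,3-dimethyloxirane-2-carboxylate | C=C1C(=O)O[C@@H]2/C=C(/C)[C@@H](O)C[C@H]3O[C@]3(C)C[C@@H](OC(=O)[C@@]3(C)O[C@H]3C)[C@@H]12 | target

## Step count and risks

Total step count: 18. Longest linear sequence: 14 steps (1–8, 10–12, 16–18).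

Steps most likely to fail:

Step 12 (SmI2 ring closure). A 10-exo ketyl addition has no direct precedent. Competing paths are pinacol coupling, direct reduction of the allylic acetate or butenolide, the C8 epimer, and migration of the lactone to O8.

Step 10 (Ni/Cr coupling). Ligand control at C6 may be modest on an enal with only a remote stereocentre, and the β-chromio acrylate may lose its Z geometry. The fallback sets out from 13 and comes back at 18. (S,S)-ProPhenol/Me2Zn addition of methyl propiolate 8 gives methyl (4R,5Z,7S,9E)-4-hydroxy-6,10-dimethyl-7,12-bis(triethylsilyloxy)dodeca-5,9-dien-2-ynoate F1. Lindlar semi-hydrogenation gives the Z-hydroxy enoate, which lactonises to (5S)-5-[(1Z,3S,5E)-2,6-dimethyl-3,8-bis(triethylsilyloxy)octa-1,5-dien-1-yl]furan-2(5H)-one F2 (same spatial arrangement at C6; the descriptor changes by CIP priority only). Morita–Baylis–Hillman hydroxymethylation with aqueous formaldehyde and DMAP gives (5R)-5-[(1Z,3S,5E)-2,6-dimethyl-3,8-bis(triethylsilyloxy)octa-1,5-dien-1-yl]-3-(hydroxymethyl)furan-2(5H)-one F3, and acetylation (Ac2O, pyridine) gives 18.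

Step 17 (epoxidation). The face of attack rests on the ring conformation, and the acid by-product could trigger transannular opening. The fallback sets out from 28 and comes back at 29: substrate control is replaced by catalyst control, using Shi's D-fructose-derived ketone with Oxone (K2CO3 buffer, MeCN/dimethoxymethane, 0 °C). Its spiro transition state gives the (R,R)-epoxide from E-trisubstituted alkenes whatever the ring conformation. No new compound is formed.

## Further compounds

F1 | step 10 | methyl (4R,5Z,7S,9E)-4-hydroxy-6,10-dimethyl-7,12-bis(triethylsilyloxy)dodeca-5,9-dien-2-ynoate | COC(=O)C#C[C@H](O)/C=C(/C)[C@@H](O[Si](CC)(CC)CC)C/C=C(\C)CCO[Si](CC)(CC)CC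
F2 | step 10 | (5S)-5-[(1Z,3S,5E)-2,6-dimethyl-3,8-bis(triethylsilyloxy)octa-1,5-dien-1-yl]furan-2(5H)-one | O=C1C=C[C@@H](/C=C(/C)[C@@H](O[Si](CC)(CC)CC)C/C=C(\C)CCO[Si](CC)(CC)CC)O1
F3 | step 10 | (5R)-5-[(1Z,3S,5E)-2,6-dimethyl-3,8-bis(triethylsilyloxy)octa-1,5-dien-1-yl]-3-(hydroxymethyl)furan-2(5H)-one | OCC1=C[C@@H](/C=C(/C)[C@@H](O[Si](CC)(CC)CC)C/C=C(\C)CCO[Si](CC)(CC)CC)OC1=O
F0 | step 17 | none | none
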